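The runs are calculated from invented constants; the scatter is artificial.

A stalled flask tempts you to blame the substrate, but in the zeta run the target rose by 6.4 percentage points in the first 0.500 min and by 0.8 points between 3.00 min and 6.00 min, inside the scatter of 1 point, with 71.5% of the substrate still there. Nobody had read the partner, so I followed it, counting one partner per target.

common to all: free catalyst 0.18 mM
- zeta: substrate 14 mM; partner 8 mM; run made earlier
- beta: substrate 22 mM; partner 8 mM; run made earlier
- gamma: substrate 10 mM; partner 16 mM; run made earlier
- flask: substrate 10 mM; partner 8.00 mM

| run | time / min | target / % | substrate / % |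
|---|---|---|---|
| zeta | 0.500 | 6.4 | 92.1 |
| zeta | 1.33 | 10.9 | 86.4 |
| zeta | 3.00 | 14.7 | 76.6 |
| zeta | 6.00 | 15.5 | 71.5 |
| beta | 1.50 | 7.4 | 85.4 |
| beta | 3.00 | 11.5 | 79.4 |
| beta | 5.00 | 11.9 | 79.1 |
| beta | 6.00 | 11.6 | 77.3 |
| gamma | 1.50 | 18.0 | 77.7 |
| gamma | 3.00 | 19.3 | 69.5 |
| gamma | 5.00 | 21.0 | 64.0 |
| gamma | 6.00 | 24.1 | 62.3 |

(each reading ± 1 percentage point)

- the earlier runs were read with a standard deviation of 1 percentage point
- no earlier run changes the charge of free catalyst; that part of a forecast is a guess

1. apparent order in free catalyst when 30% of the substrate are converted (percent change of the rate of making target for one percent more free catalyst charged)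
2. apparent order in partner when 30% of the substrate are converted (percent change of the rate of making target for one percent more partner charged)
3. factor on the rate of making target when 30% of the substrate are converted if partner is charged twice over

From zeta I took the partner yield, the share of the partner charge standing as target at the last reading, 27.1%, which leaves 72.9% of the charge not accounted for as target.

Then I turned the settings. Substrate first: by hand, going from 14 mM to 22 mM should lift the target from 2.17 mM to 3.41 mM if substrate set the level, but beta read 2.55 mM, less than that. Partner next: gamma charged twice the partner of zeta, and less substrate, 10 mM against 14 mM, so two settings differed; at a fixed yield the doubled partner should double the target, but gamma read 2.41 mM, a yield of 15.1%, and I use the zeta yield with the partner charge held at 8.00 mM. For the flask that gave a target level of 2.17 mM. I took the rate at fixed conversion as proportional to the partner left, which put the doubling factor near 2 and the partner order near one. Free catalyst stood at 0.18 mM in zeta, beta and gamma, so my order in it, which I put above one, was a guess.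

The forecast, which differed from me on partner, gave 2 in free catalyst, 0.6 in partner and a factor of 1.5, holding that “Partner is barely consumed”.

The flask gave 3.7 in free catalyst, 1.8 in partner and a factor of 2.33.

    substrate + free catalyst ⇌ catalyst intermediate A (K = 56.0 L mol⁻¹, k = 9300 L mol⁻¹ s⁻¹)
    partner + catalyst intermediate A → catalyst intermediate B (k = 130 L mol⁻¹ s⁻¹)
    catalyst intermediate B → released group + catalyst intermediate C (k = 1.20 s⁻¹)
    catalyst intermediate C → free catalyst + target (k = 1.10 s⁻¹)
    substrate + released group → side product (k = 0.640 L mol⁻¹ s⁻¹)
    2 partner → self-condensation product (k = 3.80 L mol⁻¹ s⁻¹)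

Partner was the limiting reagent in the flask, with 0.44% of its charge left at 8.00 min against 64% of the substrate. The partner yield gave 2.17 mM of target for the flask, which held 1.97 mM at 80.0 min. On beta, the same yield gives 9.86% of the substrate charged, and the last reading there was 11.6%.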